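The ten-membered carbocycle (C1–C10 of the 11-oxabicyclo[8.1.0]undec-6-ene core) is made one atom too large: as an eleven-membered thiacycle in which sulfur bridges C6, the carbon carrying the vinylic methyl, and C7. A Ramberg–Bäcklund ring contraction of the derived sulfone expels the sulfur as SO2, forms the C6–C7 bond and delivers the Z-trisubstituted C6=C7 alkene in one operation, both C6 epimers converging on it. The sulfone precursor is an open chain whose C2–C4 stereotriad comes from an auxiliary-controlled anti-aldol and a 1,3-syn reduction; sulfur enters by conjugate addition and closes the ring by S-alkylation. Hydroxyl-directed epoxidation and acylation at O4 finish.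

Key step: step 11

Remarks on the chemistry:
- Position labels C1–C10 in the Why lines use the target numbering for every intermediate: C1 epoxide CH, C2 CH(OH), C3 CH(iPr), C4 CH(O-acyl), C5 CH2, C6 C(Me)=, C7 =CH, C8 and C9 CH2, C10 epoxide C(Me). Systematic names carry their own locants.
- The sulfur-bearing carbon (later C6) is carried as a mixture of epimers from step 6 to step 10, and enone 10 as an E/Z mixture; both are erased later.
- Assumption: the magnesium-chelated Z-enolate of imide 6 reacts on the face away from the benzyl group, as in alkylations of such imides, so the (R)-auxiliary is the one required.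

Step 1
Reactants: 1 5-chloropent-1-yne
Product: 4 (E)-6-chloro-3-methylhex-2-en-1-ol, via alkenylalane 2 (not isolated), via lithium alanate 3 (not isolated)
Conditions: AlMe3, Cp2ZrCl2 (cat.), CH2Cl2, 0 °C to rt; then n-BuLi, THF, −78 °C; (CH2O)n, −78 °C to rt; aq. HCl
Reagents that add atoms: trimethylaluminium C[Al](C)C; paraformaldehyde (as formaldehyde) C=O
Why: Negishi carboalumination adds Me and Al syn across the terminal alkyne with Al on the terminal carbon, fixing the E trisubstituted alkene, and the derived alanate is hydroxymethylated with retention of geometry.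

Step 2
Reactants: 4 (E)-6-chloro-3-methylhex-2-en-1-ol
Product: 5 (E)-6-chloro-3-methylhex-2-enal
Conditions: MnO2, CH2Cl2, rt
Reagents that add atoms: none
Why: Allylic oxidation with MnO2 stops at the aldehyde, spares the primary chloride and keeps the E geometry.

Step 3
Reactants: 5 (E)-6-chloro-3-methylhex-2-enal; 6 (R)-4-benzyl-3-(3-methylbutanoyl)oxazolidin-2-one
Product: 8 (R)-4-benzyl-3-[(2S,3S,4E)-8-chloro-3-hydroxy-5-methyl-2-(propan-2-yl)oct-4-enoyl]oxazolidin-2-one, via trimethylsilyl ether 7 (not isolated)
Conditions: MgCl2 (cat.), Et3N, TMSCl, EtOAc, rt; then TFA (cat.), MeOH, rt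
Reagents that add atoms: none
Why: Magnesium-halide-catalysed direct anti-aldol of an N-acyloxazolidinone (Evans aldol family): the chelated Z-enolate adds to the non-enolisable enal through a boat transition state on the face away from the benzyl group, so the auxiliary sets C3 and the anti-related C2, and silyl transfer turns the catalyst over before acidic methanol removes the silyl group.

Step 4
Reactants: 8 aldol adduct
Product: 9 (2S,3S,4E)-8-chloro-3-hydroxy-N-methoxy-N,5-dimethyl-2-(propan-2-yl)oct-4-enamide
Conditions: MeONHMe·HCl, AlMe3, CH2Cl2, −15 °C to rt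
Reagents that add atoms: N,O-dimethylhydroxylamine hydrochloride CNOC.Cl
Why: Weinreb amide formation by aluminium amide transamination, assisted by the free β-hydroxyl, should cleave the imide at the exocyclic carbonyl without epimerising C3.

Step 5
Reactants: 9 Weinreb amide
Product: 10 (5S,6S,7E)-11-chloro-6-hydroxy-8-methyl-5-(propan-2-yl)undeca-2,7-dien-4-one (2E/2Z mixture)
Conditions: prop-1-enylmagnesium bromide (excess), THF, −20 to 0 °C; cold aq. NH4Cl
Reagents that add atoms: prop-1-enylmagnesium bromide CC=C[Mg]Br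
Why: Weinreb ketone synthesis: the chelated tetrahedral magnesium intermediate prevents over-addition, and the geometry of the new enone is irrelevant because that double bond is consumed in step 6.

Step 6
Reactants: 10 enone
Product: 11 S-[(5S,6S,7E)-11-chloro-6-hydroxy-8-methyl-4-oxo-5-(propan-2-yl)undec-7-en-2-yl] ethanethioate (C2 epimers)
Conditions: AcSH, Et3N (cat.), CH2Cl2, 0 °C to rt, dark
Reagents that add atoms: thioacetic acid CC(=O)S
Why: Thia-Michael addition of thioacetic acid proceeds under near-neutral conditions that spare the β-hydroxy ketone; the new sulfur-bearing centre (later C6) forms unselectively and is erased in step 11.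

Step 7
Reactants: 11 β-hydroxy ketone thioacetate
Product: 13 S-[(4R,5R,6S,7E)-11-chloro-4,6-dihydroxy-8-methyl-5-(propan-2-yl)undec-7-en-2-yl] ethanethioate (C2 epimers), via diethylboron chelate 12 (not isolated)
Conditions: Et2BOMe, THF/MeOH (4:1), −78 °C; NaBH4, −78 °C; AcOH, then co-evaporation with MeOH
Reagents that add atoms: none
Why: Narasaka–Prasad reduction: the diethylboron chelate adopts a half-chair with the isopropyl group equatorial, and external axial hydride delivery gives the 1,3-syn diol, setting C4 relative to C2.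

Step 8
Reactants: 13 diol
Product: 14 S-[(4R,5R,6S,7E)-4,6-bis[(tert-butyldimethylsilyl)oxy]-11-chloro-8-methyl-5-(propan-2-yl)undec-7-en-2-yl] ethanethioate (C2 epimers)
Conditions: TBSOTf, 2,6-lutidine, CH2Cl2, −78 to 0 °C
Reagents that add atoms: tert-butyldimethylsilyl trifluoromethanesulfonate CC(C)(C)[Si](C)(C)OS(=O)(=O)C(F)(F)F
Why: The silyl triflate with a hindered pyridine base silylates both hindered secondary hydroxyls and leaves thioester and chloride untouched.

Step 9
Reactants: 14 bis-silyl ether
Product: 16 (5E,7S,8R,9R)-7,9-bis[(tert-butyldimethylsilyl)oxy]-5,11-dimethyl-8-(propan-2-yl)thiacycloundec-5-ene (C11 epimers), via caesium thiolate 15 (not isolated)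
Conditions: Cs2CO3, NaI (cat.), MeOH/DMF (1:10, degassed), 50 °C, slow addition to high dilution
Reagents that add atoms: none
Why: Methanolysis of the thioacetate frees a caesium thiolate that closes the eleven-membered ring by intramolecular SN2 displacement (11-exo-tet) of the primary chloride (caesium thiolate macrocyclisation).

Step 10
Reactants: 16 cyclic sulfide
Product: 18 (5E,7S,8R,9R)-7,9-bis[(tert-butyldimethylsilyl)oxy]-5,11-dimethyl-8-(propan-2-yl)thiacycloundec-5-ene 1,1-dioxide (C11 epimers), via sulfoxide 17 (not isolated)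
Conditions: (NH4)6Mo7O24·4H2O (cat.), 30% H2O2, EtOH, 0 °C to rt
Reagents that add atoms: hydrogen peroxide OO
Why: Molybdate-catalysed peroxide oxidation takes the sulfide through the sulfoxide to the sulfone and is chemoselective for sulfur over the trisubstituted alkene.

Step 11
Reactants: 18 cyclic sulfone
Product: 21 (1Z,5E,7S,8R,9R)-7,9-bis[(tert-butyldimethylsilyl)oxy]-1,5-dimethyl-8-(propan-2-yl)cyclodeca-1,5-diene, via α-bromo sulfone 19 (not isolated), via episulfone 20 (not isolated)
Conditions: CBr2F2, KOH/Al2O3, t-BuOH/CH2Cl2, 0 °C to rt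
Reagents that add atoms: none
Why: KOH on alumina deprotonates the sulfone at the C7 methylene and CBr2F2 brominates the carbanion to give 19; deprotonation at the C6 methine then displaces bromide in a 1,3-elimination (3-exo-tet closure of the thiirane 1,1-dioxide 20, which forms the C6–C7 bond), and cheletropic loss of SO2 leaves the C6=C7 alkene in a carbocycle one atom smaller than the thiacycle. This is the Ramberg–Bäcklund reaction in its one-pot halogenative form, used as a ring contraction of a cyclic sulfone. No stereocentre is created: the C6 centre of 18 is destroyed, and because the α-sulfonyl positions epimerise under KOH both C6 epimers funnel into one alkene. The Z geometry (ring bonds to C5 and C8 cis) should follow from the cis-fused episulfone, which on a ten-membered ring is less strained than the trans-fused one and is also the usual kinetic product with hydroxide bases. The step needs mono-bromination at C7 rather than double bromination, which the more acidic and less hindered methylene should provide, and it needs the C1=C10 alkene and the oxygens to stay untouched, which the weakly electrophilic difluorocarbene by-product and the two silyl ethers should secure.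

Step 12
Reactants: 21 bis-silyl diene
Product: 22 (1R,2R,3S,4E,8Z)-5,9-dimethyl-2-(propan-2-yl)cyclodeca-4,8-diene-1,3-diol
Conditions: TBAF, THF, rt to 45 °C
Reagents that add atoms: none
Why: Fluoride-induced desilylation under non-acidic conditions at mild temperature avoids the acid-triggered transannular cyclisation and the thermal Cope rearrangement open to a cyclodeca-1,5-diene.

Step 13
Reactants: 22 diene diol
Product: 23 (1S,2R,3R,4R,6Z,10S)-6,10-dimethyl-3-(propan-2-yl)-11-oxabicyclo[8.1.0]undec-6-ene-2,4-diol
Conditions: VO(acac)2 (cat.), t-BuOOH (1.1 equiv), CH2Cl2, 0 °C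
Reagents that add atoms: tert-butyl hydroperoxide CC(C)(C)OO
Why: Vanadium-catalysed hydroxyl-directed epoxidation: the allylic C2 vanadate should reach the C1=C10 alkene much faster than the homoallylic C4 hydroxyl reaches C6=C7, and with C2–H held in the alkene plane by allylic 1,3-strain against the cis methyl on C10 the oxygen arrives on the hydroxyl-bearing face, giving the threo epoxy alcohol and setting C1 and C10.

Step 14
Reactants: 23 epoxy diol; 24 3,4,5-trimethoxybenzoyl chloride
Product: 25 (1S,2R,3S,4R,6Z,10S)-2-hydroxy-6,10-dimethyl-3-(propan-2-yl)-11-oxabicyclo[8.1.0]undec-6-en-4-yl 3,4,5-trimethoxybenzoate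
Conditions: pyridine, DMAP (cat.), CH2Cl2, −20 to 0 °C
Reagents that add atoms: none
Why: DMAP-catalysed acylation should go to the C4 hydroxyl, which has a CH2 neighbour, in preference to the C2 hydroxyl, which is flanked by the epoxide carbon with its cis methyl and by the isopropyl-bearing carbon and is hydrogen-bonded to the epoxide oxygen; the basic medium protects the acid-labile epoxide.

Compound list
1 | 5-chloropent-1-yne | C#CCCCCl | starting material
2 | (E)-(5-chloro-2-methylpent-1-en-1-yl)dimethylalane | C[Al](C)/C=C(\C)CCCCl | intermediate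
3 | lithium butyl[(E)-5-chloro-2-methylpent-1-en-1-yl]dimethylaluminate | [Li+].CCCC[Al-](C)(C)/C=C(\C)CCCCl | intermediate
4 | (E)-6-chloro-3-methylhex-2-en-1-ol | OC/C=C(\C)CCCCl | intermediate
5 | (E)-6-chloro-3-methylhex-2-enal | O=C/C=C(\C)CCCCl | intermediate
6 | (R)-4-benzyl-3-(3-methylbutanoyl)oxazolidin-2-one | CC(C)CC(=O)N1[C@H](Cc2ccccc2)COC1=O | starting material
7 | trimethylsilyl ether of 8 | ClCCC/C(C)=C/[C@H](O[Si](C)(C)C)[C@H](C(C)C)C(=O)N1[C@H](Cc2ccccc2)COC1=O | intermediate
8 | (R)-4-benzyl-3-[(2S,3S,4E)-8-chloro-3-hydroxy-5-methyl-2-(propan-2-yl)oct-4-enoyl]oxazolidin-2-one | ClCCC/C(C)=C/[C@H](O)[C@H](C(C)C)C(=O)N1[C@H](Cc2ccccc2)COC1=O | intermediate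
9 | (2S,3S,4E)-8-chloro-3-hydroxy-N-methoxy-N,5-dimethyl-2-(propan-2-yl)oct-4-enamide | ClCCC/C(C)=C/[C@H](O)[C@H](C(C)C)C(=O)N(C)OC | intermediate
10 | (5S,6S,7E)-11-chloro-6-hydroxy-8-methyl-5-(propan-2-yl)undeca-2,7-dien-4-one (2E/2Z mixture) | ClCCC/C(C)=C/[C@H](O)[C@H](C(C)C)C(=O)C=CC | intermediate
11 | S-[(5S,6S,7E)-11-chloro-6-hydroxy-8-methyl-4-oxo-5-(propan-2-yl)undec-7-en-2-yl] ethanethioate (C2 epimers) | ClCCC/C(C)=C/[C@H](O)[C@H](C(C)C)C(=O)CC(C)SC(C)=O | intermediate
12 | O-diethylboryl chelate of 11 | ClCCC/C(C)=C/[C@H](OB(CC)CC)[C@H](C(C)C)C(=O)CC(C)SC(C)=O | intermediate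
13 | S-[(4R,5R,6S,7E)-11-chloro-4,6-dihydroxy-8-methyl-5-(propan-2-yl)undec-7-en-2-yl] ethanethioate (C2 epimers) | ClCCC/C(C)=C/[C@H](O)[C@H](C(C)C)[C@H](O)CC(C)SC(C)=O | intermediate
14 | S-[(4R,5R,6S,7E)-4,6-bis[(tert-butyldimethylsilyl)oxy]-11-chloro-8-methyl-5-(propan-2-yl)undec-7-en-2-yl] ethanethioate (C2 epimers) | ClCCC/C(C)=C/[C@H](O[Si](C)(C)C(C)(C)C)[C@H](C(C)C)[C@H](O[Si](C)(C)C(C)(C)C)CC(C)SC(C)=O | intermediate
15 | caesium thiolate from 14 | ClCCC/C(C)=C/[C@H](O[Si](C)(C)C(C)(C)C)[C@H](C(C)C)[C@H](O[Si](C)(C)C(C)(C)C)CC(C)[S-].[Cs+] | intermediate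
16 | (5E,7S,8R,9R)-7,9-bis[(tert-butyldimethylsilyl)oxy]-5,11-dimethyl-8-(propan-2-yl)thiacycloundec-5-ene (C11 epimers) | CC1C[C@@H](O[Si](C)(C)C(C)(C)C)[C@@H](C(C)C)[C@@H](O[Si](C)(C)C(C)(C)C)/C=C(\C)CCCS1 | intermediate
17 | 1-oxide of 16 (sulfoxide, mixture at S and C11) | CC1C[C@@H](O[Si](C)(C)C(C)(C)C)[C@@H](C(C)C)[C@@H](O[Si](C)(C)C(C)(C)C)/C=C(\C)CCCS1=O | intermediate
18 | (5E,7S,8R,9R)-7,9-bis[(tert-butyldimethylsilyl)oxy]-5,11-dimethyl-8-(propan-2-yl)thiacycloundec-5-ene 1,1-dioxide (C11 epimers) | CC1C[C@@H](O[Si](C)(C)C(C)(C)C)[C@@H](C(C)C)[C@@H](O[Si](C)(C)C(C)(C)C)/C=C(\C)CCCS1(=O)=O | intermediate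
19 | 2-bromo derivative of 18 (α-bromo sulfone, bromine on the ring CH2 next to sulfur) | CC1C[C@@H](O[Si](C)(C)C(C)(C)C)[C@@H](C(C)C)[C@@H](O[Si](C)(C)C(C)(C)C)/C=C(\C)CCC(Br)S1(=O)=O | intermediate
20 | episulfone: (4E)-6,8-bis[(tert-butyldimethylsilyl)oxy]-4,10-dimethyl-7-(propan-2-yl)-11-thiabicyclo[8.1.0]undec-4-ene 11,11-dioxide, configured at the three carbinol-chain centres as 18 | CC12C[C@@H](O[Si](C)(C)C(C)(C)C)[C@@H](C(C)C)[C@@H](O[Si](C)(C)C(C)(C)C)/C=C(\C)CCC1S2(=O)=O | intermediate
21 | (1Z,5E,7S,8R,9R)-7,9-bis[(tert-butyldimethylsilyl)oxy]-1,5-dimethyl-8-(propan-2-yl)cyclodeca-1,5-diene | CC(C)(C)[Si](C)(C)O[C@@H]1C/C(C)=C\CC/C(C)=C/[C@H](O[Si](C)(C)C(C)(C)C)[C@@H]1C(C)C | intermediate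
22 | (1R,2R,3S,4E,8Z)-5,9-dimethyl-2-(propan-2-yl)cyclodeca-4,8-diene-1,3-diol | O[C@@H]1C/C(C)=C\CC/C(C)=C/[C@H](O)[C@@H]1C(C)C | intermediate
23 | (1S,2R,3R,4R,6Z,10S)-6,10-dimethyl-3-(propan-2-yl)-11-oxabicyclo[8.1.0]undec-6-ene-2,4-diol | O[C@@H]1C/C(C)=C\CC[C@]2(C)O[C@H]2[C@H](O)[C@@H]1C(C)C | intermediate
24 | 3,4,5-trimethoxybenzoyl chloride | COc1cc(C(Cl)=O)cc(OC)c1OC | starting material
25 | (1S,2R,3S,4R,6Z,10S)-2-hydroxy-6,10-dimethyl-3-(propan-2-yl)-11-oxabicyclo[8.1.0]undec-6-en-4-yl 3,4,5-trimethoxybenzoate | COc1cc(C(=O)O[C@@H]2C/C(C)=C\CC[C@]3(C)O[C@H]3[C@H](O)[C@@H]2C(C)C)cc(OC)c1OC | target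

Total step count: 14. Longest linear sequence: 14 steps (1 to 25); 6 and 24 are commercial and enter directly.

Steps most likely to fail

Step 11 (ring contraction). Halogen transfer and 1,3-elimination may fall out of step: the methylene next to sulfur may be brominated twice before the slow methine deprotonation closes the episulfone, or the ring-fusion geometry may be fixed under kinetic control only and erode the cis (Z) outcome. The fallback separates halogenation from extrusion and puts the geometry under thermodynamic control. It sets out from sulfone 18: kinetic lithiation at the ring CH2 next to sulfur (LiHMDS, THF, −78 °C) and a quench with hexachloroethane should give the isolated α-chloro sulfone F1 as a mono-halide. Treatment with t-BuOK in THF (−78 to 0 °C) should then close episulfone 20. Its remaining ring C–H next to sulfur is acidic enough for the alkoxide to equilibrate the ring fusion to the less strained cis isomer before SO2 is lost, which comes back to the route at 21.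

Step 9 (eleven-membered ring closure). Intermolecular S-alkylation to oligomers and oxidative coupling of the liberated thiolate to disulfides may outrun the irreversible intramolecular displacement. The fallback closes the ring by a reversible conjugate addition, so that open-chain oligomers can revert. It sets out from enone 10: NaSH in degassed DMF under high dilution should displace the primary chloride to give the thiol enone F2. Base-catalysed intramolecular thia-Michael addition should then close it to the eleven-membered β-keto sulfide F3; initial conjugate addition of hydrosulfide followed by ring-closing displacement leads to the same compound. Narasaka–Prasad reduction (Et2BOMe, NaBH4, −78 °C) should give the cyclic syn diol F4, and TBSOTf/2,6-lutidine comes back to the route at 16.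

Step 14 (site-selective acylation). The two secondary hydroxyls may be acylated with insufficient discrimination, giving the regioisomeric ester or the diester. The fallback tells them apart by oxidation state before the epoxide is introduced. It sets out from diene diol 22: MnO2 should oxidise only the allylic C2 hydroxyl, giving the hydroxy enone F5. The remaining C4 hydroxyl is acylated with 24 (pyridine, DMAP, low temperature) to the keto ester F6. Luche reduction (NaBH4, CeCl3, MeOH, −78 °C), or a Corey–Bakshi–Shibata reduction if the ring face bias is insufficient, should return the C2 allylic alcohol as the mono-ester F7. VO(acac)2/t-BuOOH epoxidation, now with a single directing hydroxyl, comes back to the route at 25.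

Further compounds
F1 | step 11 | (5E,7S,8R,9R)-7,9-bis[(tert-butyldimethylsilyl)oxy]-2-chloro-5,11-dimethyl-8-(propan-2-yl)thiacycloundec-5-ene 1,1-dioxide | CC1C[C@@H](O[Si](C)(C)C(C)(C)C)[C@@H](C(C)C)[C@@H](O[Si](C)(C)C(C)(C)C)/C=C(\C)CCC(Cl)S1(=O)=O
F2 | step 9 | (5S,6S,7E)-6-hydroxy-8-methyl-5-(propan-2-yl)-11-sulfanylundeca-2,7-dien-4-one | SCCC/C(C)=C/[C@H](O)[C@H](C(C)C)C(=O)C=CC
F3 | step 9 | (5E,7S,8S)-7-hydroxy-5,11-dimethyl-8-(propan-2-yl)thiacycloundec-5-en-9-one (C11 epimers) | CC1CC(=O)[C@@H](C(C)C)[C@@H](O)/C=C(\C)CCCS1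
F4 | step 9 | (5E,7S,8R,9R)-5,11-dimethyl-8-(propan-2-yl)thiacycloundec-5-ene-7,9-diol (C11 epimers) | CC1C[C@@H](O)[C@@H](C(C)C)[C@@H](O)/C=C(\C)CCCS1
F5 | step 14 | (2E,6Z,9R,10R)-9-hydroxy-3,7-dimethyl-10-(propan-2-yl)cyclodeca-2,6-dien-1-one | O[C@@H]1C/C(C)=C\CC/C(C)=C/C(=O)[C@@H]1C(C)C
F6 | step 14 | 3,4,5-trimethoxybenzoate of F5 at its hydroxyl | COc1cc(C(=O)O[C@@H]2C/C(C)=C\CC/C(C)=C/C(=O)[C@@H]2C(C)C)cc(OC)c1OC
F7 | step 14 | allylic alcohol mono-ester (25 without the epoxide oxygen) | COc1cc(C(=O)O[C@@H]2C/C(C)=C\CC/C(C)=C/[C@H](O)[C@@H]2C(C)C)cc(OC)c1OC
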